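Atoms carry labdane numbers (C-1 to C-20) throughout.

## Retrosynthetic overview

- **Oxirane (last ring):** Sharpless epoxidation of the (E)-allylic alcohol. The C-8 methylene comes from a ketone and the C-15 alcohol from an enoate.
- **Rings A and B (formed together, first):** intramolecular Diels–Alder reaction of an acyclic triene, making bonds C3–C4 and C5–C10. The partners are the (Z)-diene C10=C1–C2=C3 and the (E)-2-methylenoate C4=C5. The C-19 ester is the activating group, and C-9 controls C-4, C-5 and C-10.
- **(Z)-Diene:** a temporary silicon tether on the C-8 carbinol (ring-closing metathesis, then vinyl cross-coupling) starting from an isopropenyl carbinol.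
- **C8–C9 bond and C-9:** enantioselective Nozaki–Hiyama–Kishi allylation. The aldehyde comes from pent-4-enal and methyl methacrylate, and the allyl chloride from methyl geranate.

Assumption: the SMILES is read literally. H-5, C-20, C-11 and the C-4 ester lie on one face, giving a cis-fused (5β-H) decalin with (4S,5S,9S,10R,13R,14R) configuration, not the usual trans-labdane.

## Route

Step 1
Reactants: 1 pent-4-enal; 2 methyl methacrylate
Product: 3 methyl (2E)-2-methyl-6-oxohex-2-enoate
Conditions: second-generation Hoveyda–Grubbs catalyst (3 mol %), 2 (5 equiv), CH2Cl2, 40 °C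
Reagents that add atoms: methyl methacrylate (2), C=C(C)C(=O)OC
Why: Olefin cross-metathesis of a reactive terminal alkene with the slowly homodimerising methacrylate favours the cross product and gives the (E)-trisubstituted enoate (ester trans to the chain), the geometry that later fixes C-4 relative to C-5, and the aldehyde is tolerated.

Step 2
Reactants: 4 methyl geranate, methyl (2E)-3,7-dimethylocta-2,6-dienoate
Product: 5 methyl (2E)-6-chloro-3,7-dimethylocta-2,7-dienoate (racemic)
Conditions: Ca(OCl)2, CO2 (s), CH2Cl2/H2O, 0 °C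
Reagents that add atoms: calcium hypochlorite, [Ca+2].[O-]Cl.[O-]Cl
Why: Ene-type allylic chlorination, in which HOCl attacks only the electron-rich 6,7-alkene (the 2,3-alkene is deactivated by the ester) and a methyl proton is lost, gives the transposed secondary allylic chloride as a racemate whose stereocentre is erased in the next step.

Step 3
Reactants: 5 methyl (2E)-6-chloro-3,7-dimethylocta-2,7-dienoate; 3 methyl (2E)-2-methyl-6-oxohex-2-enoate
Product: 8 dimethyl (2E,6S,7R,10E)-6-hydroxy-2,10-dimethyl-7-(prop-1-en-2-yl)dodeca-2,10-dienedioate (C-6 = labdane C-8, C-7 = labdane C-9), via allylchromium dichloride 6 (not isolated), via trimethylsilyl ether 7 (not isolated)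
Conditions: CrCl2 (10 mol %), chiral bis(oxazolinyl)carbazole ligand (12 mol %), Mn, Me3SiCl, iPr2NEt, THF, 0 °C; then 1 M HCl
Reagents that add atoms: none
Why: In this catalytic asymmetric Nozaki–Hiyama–Kishi allylation, divalent chromium reduces either enantiomer of 5 to the same (E)-configured trivalent allylchromium 6, which adds through its γ-carbon in a closed chair transition state (anti C-8/C-9) to the Re face of 3 chosen by the ligand, so C-9 is set as needed and the minor syn isomer is removed by chromatography.

Step 4
Reactants: 8 the homoallylic alcohol; 9 chloro(dimethyl)vinylsilane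
Product: 10 dimethyl (2E,6S,7R,10E)-6-{[dimethyl(vinyl)silyl]oxy}-2,10-dimethyl-7-(prop-1-en-2-yl)dodeca-2,10-dienedioate
Conditions: Et3N, DMAP (cat.), CH2Cl2, 0 °C to rt
Reagents that add atoms: chloro(dimethyl)vinylsilane (9), C=C[Si](C)(C)Cl
Why: Ordinary silyl ether formation places a vinylsilane within reach of the isopropenyl group and touches no stereocentre.

Step 5
Reactants: 10 the vinylsilyl ether
Product: 11 methyl (2E)-5-{(5R,6S)-5-[(3E)-5-methoxy-3-methyl-5-oxopent-3-en-1-yl]-2,2,4-trimethyl-5,6-dihydro-2H-1,2-oxasilin-6-yl}-2-methylpent-2-enoate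
Conditions: Mo(=CHCMe2Ph)(=N-2,6-iPr2C6H3)[OCMe(CF3)2]2 (7 mol %), benzene, rt
Reagents that add atoms: none
Why: In this ring-closing metathesis only the vinylsilane and the 1,1-disubstituted alkene are accessible to the catalyst (both enoates are trisubstituted and electron-poor), and the six-membered oxasiline can hold only a cis ring alkene, so silicon ends up cis to C-9 on the new C1=C10 bond.

Step 6
Reactants: 11 the cyclic siloxane; 12 bromoethene
Product: 13 dimethyl (2E,6S,7R,10E)-6-hydroxy-2,10-dimethyl-7-[(2Z)-penta-2,4-dien-2-yl]dodeca-2,10-dienedioate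
Conditions: Pd(dba)2 (5 mol %), nBu4NF·3H2O (2 equiv), THF, rt
Reagents that add atoms: bromoethene (12), C=CBr
Why: In this Hiyama–Denmark cross-coupling, fluoride activates the siloxane for transmetalation to palladium and the C–Si bond is replaced by vinyl with retention, which gives the otherwise contra-steric (Z)-trisubstituted diene (C-9 cis to C-2) and frees the carbinol.

Step 7 (key step)
Reactants: 13 the (Z)-dienyl carbinol
Product: 14 dimethyl 8β-hydroxy-17-nor-5β-labda-1,13(E)-diene-15,19-dioate (cis-decalin; 5β-H, 9α-H, 10β-CH3, 4β-CO2Me, 4α-CH3)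
Conditions: toluene (5 mM), BHT, 175 °C, sealed tube, 36 h
Reagents that add atoms: none
Why: In this intramolecular Diels–Alder reaction the tether sits on the inside (Z) position of the diene, so only the cis-fused transition state can be reached, suprafacial addition of the (E)-enoate puts H-5, C-20 and the endo CO2Me on one face (C-4, C-5, C-10), and A(1,3) strain keeps H-9 in the diene plane so that the chair-like tether with the C-11 chain equatorial exposes a single diene face, which relays C-9 to the three new centres and holds H-9 out of alignment for the competing [1,5]-hydrogen shift.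

Step 8
Reactants: 14 the cycloadduct
Product: 15 dimethyl 8β-hydroxy-17-nor-5β-labd-13(E)-ene-15,19-dioate
Conditions: 2-nitrobenzenesulfonyl hydrazide (10 equiv, portions), Et3N, CH2Cl2, rt
Reagents that add atoms: none
Why: Diimide reduction transfers H2 in a concerted syn fashion and discriminates by substitution, so the cis-disubstituted C1=C2 bond is saturated while the trisubstituted, conjugated C13=C14 bond remains.

Step 9
Reactants: 15 the saturated carbinol
Product: 16 dimethyl 8-oxo-17-nor-5β-labd-13(E)-ene-15,19-dioate
Conditions: Dess–Martin periodinane, CH2Cl2, rt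
Reagents that add atoms: none
Why: Dess–Martin oxidation is fast and nearly neutral, so the C-8 carbinol centre is removed without epimerising C-9, which is now α to the ketone.

Step 10
Reactants: 16 the ketone
Product: 17 dimethyl 5β-labda-8(17),13(E)-diene-15,19-dioate
Conditions: Zn, CH2Br2, TiCl4, THF/CH2Cl2, 0 °C to rt
Reagents that add atoms: dibromomethane, BrCBr
Why: Takai–Lombardo methylenation uses a non-basic gem-dimetallic reagent that converts hindered, enolisable ketones into methylene groups without epimerising C-9 and leaves both esters alone.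

Step 11
Reactants: 17 the diester
Product: 18 methyl 15-hydroxy-5β-labda-8(17),13(E)-dien-19-oate
Conditions: iBu2AlH (2.2 equiv), CH2Cl2, −78 °C; Rochelle salt
Reagents that add atoms: none
Why: This chemoselective hydride 1,2-reduction takes the unhindered conjugated C-15 ester at −78 °C, whereas the neopentyl C-19 ester, flanked by C-20, is too shielded to react.

Step 12
Reactants: 18 the allylic alcohol
Product: 19 methyl (13R,14R)-13,14-epoxy-15-hydroxy-5β-labd-8(17)-en-19-oate (target)
Conditions: Ti(OiPr)4 (10 mol %), D-(−)-diethyl tartrate (12 mol %), tBuOOH, 4 Å molecular sieves, CH2Cl2, −20 °C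
Reagents that add atoms: tert-butyl hydroperoxide, CC(C)(C)OO
Why: In the Sharpless asymmetric epoxidation the titanium tartrate binds the allylic alcohol, so only C13=C14 reacts (the C-8 methylene is untouched), and the D-(−)-tartrate delivers oxygen to the face that gives the (13R,14R)-epoxide, as geraniol gives its (2R,3R)-epoxide, under reagent control because the ring stereocentres are remote.

## Compound list

1 | pent-4-enal | C=CCCC=O | starting material
2 | methyl methacrylate | C=C(C)C(=O)OC | starting material
3 | methyl (2E)-2-methyl-6-oxohex-2-enoate | O=CCC/C=C(\C)C(=O)OC | intermediate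
4 | methyl geranate | CC(C)=CCC/C(C)=C/C(=O)OC | starting material
5 | methyl (2E)-6-chloro-3,7-dimethylocta-2,7-dienoate (racemic) | C=C(C)C(Cl)CC/C(C)=C/C(=O)OC | intermediate
6 | (E)-allylchromium dichloride (trivalent chromium, ligand omitted) | COC(=O)/C=C(\C)CC/C=C(\C)C[Cr](Cl)Cl | intermediate (not isolated)
7 | trimethylsilyl ether of 8 | C=C(C)[C@@H](CC/C(C)=C/C(=O)OC)[C@@H](O[Si](C)(C)C)CC/C=C(\C)C(=O)OC | intermediate (not isolated)
8 | dimethyl (2E,6S,7R,10E)-6-hydroxy-2,10-dimethyl-7-(prop-1-en-2-yl)dodeca-2,10-dienedioate | C=C(C)[C@@H](CC/C(C)=C/C(=O)OC)[C@@H](O)CC/C=C(\C)C(=O)OC | intermediate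
9 | chloro(dimethyl)vinylsilane | C=C[Si](C)(C)Cl | starting material
10 | dimethyl(vinyl)silyl ether of 8 | C=C(C)[C@@H](CC/C(C)=C/C(=O)OC)[C@@H](O[Si](C)(C)C=C)CC/C=C(\C)C(=O)OC | intermediate
11 | (5R,6S)-5,6-dihydro-2H-1,2-oxasiline | CC1=C[Si](C)(C)O[C@@H](CC/C=C(\C)C(=O)OC)[C@@H]1CC/C(C)=C/C(=O)OC | intermediate
12 | bromoethene | C=CBr | starting material
13 | dimethyl (2E,6S,7R,10E)-6-hydroxy-2,10-dimethyl-7-[(2Z)-penta-2,4-dien-2-yl]dodeca-2,10-dienedioate | C=C/C=C(/C)[C@@H](CC/C(C)=C/C(=O)OC)[C@@H](O)CC/C=C(\C)C(=O)OC | intermediate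
14 | dimethyl 8β-hydroxy-17-nor-5β-labda-1,13(E)-diene-15,19-dioate | O[C@H]1CC[C@H]2[C@](C)(C=CC[C@]2(C)C(=O)OC)[C@H]1CC/C(C)=C/C(=O)OC | intermediate
15 | dimethyl 8β-hydroxy-17-nor-5β-labd-13(E)-ene-15,19-dioate | O[C@H]1CC[C@H]2[C@](C)(CCC[C@]2(C)C(=O)OC)[C@H]1CC/C(C)=C/C(=O)OC | intermediate
16 | dimethyl 8-oxo-17-nor-5β-labd-13(E)-ene-15,19-dioate | O=C1CC[C@H]2[C@](C)(CCC[C@]2(C)C(=O)OC)[C@H]1CC/C(C)=C/C(=O)OC | intermediate
17 | dimethyl 5β-labda-8(17),13(E)-diene-15,19-dioate | C=C1CC[C@H]2[C@](C)(CCC[C@]2(C)C(=O)OC)[C@H]1CC/C(C)=C/C(=O)OC | intermediate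
18 | methyl 15-hydroxy-5β-labda-8(17),13(E)-dien-19-oate | C=C1CC[C@H]2[C@](C)(CCC[C@]2(C)C(=O)OC)[C@H]1CC/C(C)=C/CO | intermediate
19 | methyl (1S,4aR,5S,8aS)-5-{2-[(2R,3R)-3-(hydroxymethyl)-2-methyloxiran-2-yl]ethyl}-1,4a-dimethyl-6-methylidenedecahydronaphthalene-1-carboxylate | C=C1CC[C@H]2[C@](C)(CCC[C@]2(C)C(=O)OC)[C@H]1CC[C@@]1(C)O[C@@H]1CO | target

## Step count and weak points

Total step count: 12. Longest linear sequence: 11 (steps 2 to 12, from methyl geranate).

**Step 7 is the most uncertain.**
- A (Z)-diene with a tertiary carbon on its inside position reaches the s-cis form reluctantly, and two quaternary carbons are made.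
- A [1,5]-hydrogen shift could compete at 175 °C, and so could addition to the side-chain enoate.
- The fallback replaces thermal activation with a polar, Lewis-acid-driven closure of a masked substrate.
- Starting from 13, the carbinol is capped (Et3SiCl, imidazole, CH2Cl2) to give the triethylsilyl ether F1.
- MeAlCl2 (2.5 equiv, CH2Cl2, −40 to 0 °C) complexes the 2-methylenoate. The same cis-only, ester-endo closure then runs far below the temperature of the sigmatropic shift and gives the silyl-protected cycloadduct F2.
- HF·pyridine removes silicon, which returns to the route at 14.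

**Step 3 may give modest enantioselectivity or a low anti/syn ratio.** The allyl unit carries both a β-methyl group and a long γ-chain.
- The fallback changes the metal and the source of asymmetry.
- Starting from 4, allylic oxidation (SeO2 cat., tBuOOH, CH2Cl2) gives methyl (2E,6E)-8-hydroxy-3,7-dimethylocta-2,6-dienoate F3.
- Palladium-catalysed borylation (B2pin2, Pd(MeCN)4(BF4)2, DMSO/MeOH) gives the (E)-allylboronate F4.
- Chiral phosphoric acid-catalysed allylboration of aldehyde 3 (toluene, −30 °C) passes through a closed chair transition state, gives the anti adduct, and returns to the route at 8.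

**Step 6 exposes a carbinol to basic fluoride in the presence of an enoate five atoms away.** Oxa-Michael closure to a tetrahydrofuran or protodesilylation could therefore compete.
- The fallback separates the silicon removal from the carbon–carbon bond formation.
- Starting from 11, iododesilylation with retention (N-iodosuccinimide, hexafluoroisopropanol, 0 °C, aqueous work-up) gives the (Z)-vinyl iodide carbinol F5.
- A neutral Stille coupling with tributyl(vinyl)stannane (Pd2(dba)3, AsPh3, DMF, rt) returns to the route at 13.

## Further compounds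

F1 | step 7 | triethylsilyl ether of 13 | C=C/C=C(/C)[C@@H](CC/C(C)=C/C(=O)OC)[C@@H](O[Si](CC)(CC)CC)CC/C=C(\C)C(=O)OC
F2 | step 7 | triethylsilyl ether of 14 | CC[Si](CC)(CC)O[C@H]1CC[C@H]2[C@](C)(C=CC[C@]2(C)C(=O)OC)[C@H]1CC/C(C)=C/C(=O)OC
F3 | step 3 | methyl (2E,6E)-8-hydroxy-3,7-dimethylocta-2,6-dienoate | OC/C(C)=C/CC/C(C)=C/C(=O)OC
F4 | step 3 | methyl (2E,6E)-3,7-dimethyl-8-(4,4,5,5-tetramethyl-1,3,2-dioxaborolan-2-yl)octa-2,6-dienoate | CC1(C)OB(C/C(C)=C/CC/C(C)=C/C(=O)OC)OC1(C)C
F5 | step 6 | dimethyl (2E,6S,7R,10E)-6-hydroxy-7-[(1Z)-1-iodoprop-1-en-2-yl]-2,10-dimethyldodeca-2,10-dienedioate | I/C=C(/C)[C@@H](CC/C(C)=C/C(=O)OC)[C@@H](O)CC/C=C(\C)C(=O)OC
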